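**Retrosynthesis**
- Target **7** comes from global debenzylation of the hexa-O-benzyl dimer **6**.
- **6** comes from forming the C3(unit A)–C8(unit B) bond. A photochemical, deoxygenative radical C-alkylation joins the C3 radical of the 3-O-aroyl ester **5** to C8 of the 5-phenolate of **3**.
- **5** and **3** both come from (+)-taxifolin (**1**) by 7,3′,4′-tri-O-benzylation, then 3-O-aroylation of part of it. Unit A is taxifolin that has lost its own 3-oxygen.
- No heterocycle is built. Both chromanone rings and all chirality come from **1**. The new C3 centre of unit A is set trans to the C2 aryl by the C2 centre.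

**Assumptions (one line each)**
- The 5-OH is chelated to C4=O and stays free during benzylation and acylation.
- C8 is the preferred site over C6 because it is para to the 5-oxide, flanked by O7 and O1, and less hindered. Any C6 isomer is removed by chromatography.

**Step 1**
Reactants: **1** (2R,3R)-(+)-taxifolin; **2** benzyl bromide
Product: **3** (2R,3R)-7,3′,4′-tri-O-benzyltaxifolin (3-OH and 5-OH free)
Conditions: BnBr (3.3 equiv), K2CO3 (3.3 equiv), KI (cat.), DMF, 0 °C → rt, 16 h, Ar
Reagents that add atoms: benzyl bromide, BrCc1ccccc1
Why: The acidic 7-, 3′- and 4′-phenols undergo Williamson O-benzylation, while the chelated 5-OH and the aliphatic 3-OH do not react under these mild conditions. The C2/C3 stereocentres are not touched, and the trans-diequatorial arrangement is the stable one.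

**Step 2**
Reactants: **3**; **4** 3,5-bis(trifluoromethyl)benzoyl chloride
Product: **5** (2R,3R)-3-O-[3,5-bis(trifluoromethyl)benzoyl]-7,3′,4′-tri-O-benzyltaxifolin
Conditions: **4** (1.3 equiv), pyridine, DMAP (cat.), CH2Cl2, 0 °C → rt, 3 h
Reagents that add atoms: **4**, O=C(Cl)c1cc(C(F)(F)F)cc(C(F)(F)F)c1
Why: Acylation of the only free non-chelated hydroxyl gives an electron-poor, non-SNAr-prone ester. It serves as the redox-active leaving group for C3 radical generation, and the stereocentres are unchanged.

**Step 3**
Reactants: **5** (1.0 equiv, electrophile); **3** (1.5 equiv, nucleophile)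
Product: **6** hexa-O-benzyl dimer: (2S,3R)-7,3′,4′-tri-O-benzyl-5-hydroxyflavanon-3-yl attached at C8 of (2R,3R)-7,3′,4′-tri-O-benzyltaxifolin
Conditions: Cs2CO3 (1.0 equiv), DMSO (0.05 M), 405 nm LEDs, 25 °C, 24 h, Ar
Reagents that add atoms: none
Why: Proposed new method: photoexcited 5-phenolate of **3** (or its EDA complex with **5**) transfers an electron to **5**, and the radical anion fragments by C3–O cleavage with loss of ArCO2⁻ to give the electrophilic flavanon-3-yl radical. That radical adds to C8 (para to the 5-oxide) of a second phenolate molecule on the face anti to the 2-aryl group, and the resulting dienone radical anion reduces the next molecule of **5** to propagate an SRN1-type chain before tautomerising to the C8-aryl phenol. The closest known reactions are photostimulated SRN1 C-arylation of phenoxides, photochemical ortho-C-alkylation of naphtholates with α-bromoketones, and reductive cleavage of α-acyloxy ketones. Here the known reactivity is extended to a secondary flavanone α-keto radical and a flavanonol phenolate, forming the C3–C8 bond. The new C3 centre comes out 2,3-trans, and any cis epimer equilibrates to trans under the mildly basic conditions.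

**Step 4**
Reactants: **6**
Product: **7** target
Conditions: H2 (1 atm), 10% Pd/C, THF/MeOH 1:1, rt, 6 h
Reagents that add atoms: none
Why: Catalytic hydrogenolysis (O-debenzylation) removes all six benzyl ethers under neutral conditions, so the 2,3-trans stereocentres are not epimerised. The chelated C4 ketones and the free 3-OH are untouched.

**Checks done**
- Target atom map: unit A is a 5,7,3′,4′-tetrahydroxyflavanone (2S,3R, 2,3-trans) linked through C3 to C8 of unit B. Unit B is taxifolin (2R,3R) with free 3-OH, and C8 sits between C7 and C8a.
- Atom accounting: **6** = **3** + (**5** minus ArCO2H) + (−H at C8); **7** = **6** − 6 Bn + 6 H.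
- Stereochemistry: taxifolin C2 (R) has the same spatial arrangement as the flavanone C2 (S) of unit A, because CIP priorities change when the 3-OH is lost.
- Protecting-group survival: benzyl ethers and the aroyl ester are stable through Steps 1–2. The 5-OH stays chelated throughout.

**Compound list**
1 | (2R,3R)-(+)-taxifolin | O=C1c2c(O)cc(O)cc2O[C@H](c2ccc(O)c(O)c2)[C@H]1O | starting material
2 | benzyl bromide | BrCc1ccccc1 | starting material
3 | (2R,3R)-7,3′,4′-tri-O-benzyltaxifolin | O=C1c2c(O)cc(OCc3ccccc3)cc2O[C@H](c2ccc(OCc3ccccc3)c(OCc3ccccc3)c2)[C@H]1O | intermediate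
4 | 3,5-bis(trifluoromethyl)benzoyl chloride | O=C(Cl)c1cc(C(F)(F)F)cc(C(F)(F)F)c1 | starting material
5 | 3-O-aroyl ester of 3 | O=C1c2c(O)cc(OCc3ccccc3)cc2O[C@H](c2ccc(OCc3ccccc3)c(OCc3ccccc3)c2)[C@H]1OC(=O)c1cc(C(F)(F)F)cc(C(F)(F)F)c1 | intermediate
6 | hexa-O-benzyl biflavanoid | O=C1c2c(O)cc(OCc3ccccc3)cc2O[C@H](c2ccc(OCc3ccccc3)c(OCc3ccccc3)c2)[C@H]1c1c(OCc2ccccc2)cc(O)c2c1O[C@H](c1ccc(OCc3ccccc3)c(OCc3ccccc3)c1)[C@@H](O)C2=O | intermediate
7 | target | O=C1c2c(O)cc(O)cc2O[C@H](c2ccc(O)c(O)c2)[C@H]1c1c(O)cc(O)c2c1O[C@H](c1ccc(O)c(O)c1)[C@@H](O)C2=O | target

**Totals:** 4 steps; longest linear sequence 4 (1 → 3 → 5 → 6 → 7).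

**Three steps most likely to fail**
1. **Step 3, photochemical deoxygenative coupling (the new step).**
   - Risks: C6 instead of C8 attack, reduction to the 3-deoxy flavanone, flavone formation by loss of the C2–H (destroying C2), and base-induced ring opening.
   - Fallback (known chemistry): brominate **3** at C8 (NBS). Reduce **5** with SmI2 to the 3-deoxy tri-O-benzyl eriodictyol. Join them by Pd-catalysed ketone α-arylation with a mild base (Pd/Q-Phos, K3PO4), then take the product to Step 4.
2. **Step 1, selective tri-benzylation.**
   - Risks: base-mediated C2/C3 epimerisation or oxidation to the quercetin series, and over-benzylation at 3-OH.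
   - Fallback: base-free Mitsunobu benzylation (BnOH, PPh3, DIAD) of the acidic phenols, with 3-OH inversion monitored.
3. **Step 4, global hydrogenolysis.**
   - Risks: incomplete debenzylation of the crowded dimer, or over-reduction or C-ring hydrogenolysis.
   - Fallback: Lewis-acid debenzylation with BCl3 and pentamethylbenzene as cation scavenger in CH2Cl2 at −78 °C.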